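## Retrosynthetic overview

1. Target 16 is opened at the C1=C10 alkene by ring-closing metathesis to the acyclic epoxy alcohol 15. The oxirane is the first ring formed (step 7) and the ten-membered carbocycle the last (step 8).
2. The C4–C5 oxirane of 15 comes from hydroxyl-directed threo epoxidation of the E-allylic alcohol 14. 14 comes from 11 by C8–O acylation with 3,4,5-trimethoxybenzoyl chloride and C6–O desilylation.
3. The C8–C9 bond comes from a chiral phosphoric acid-catalysed methallylboration of aldehyde 8, which sets C8 under catalyst control.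
4. The C6–C7 bond comes from a new IDPi-catalysed anti Mukaiyama aldol of the isovaleraldehyde enolsilane 7 with enal 5. This metal-free step sets the first stereocentres (C6, C7) and leaves C6–O silyl-protected.
5. Enal 5 comes from hex-1-en-5-yne by carboalumination/hydroxymethylation and oxidation; 7 comes from 3-methylbutanal.

Assumption and convention: atom labels C1–C15 follow germacrane numbering of the target (C4–C5 oxirane, C6 OH, C7 isopropyl, C8 ester, C1=C10 alkene); compounds 1, 6, 9, 12 and both catalyst antipodes are taken as purchasable; CIP descriptors of untouched centres change between some intermediates only because substituent priorities change.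

## Route

Step 1
Reactants: 1 hex-1-en-5-yne
Product: 4 (2E)-3-methylhepta-2,6-dien-1-ol, via alkenylalane 2 (not isolated), via lithium aluminate 3 (not isolated)
Conditions: Me3Al (2 equiv), Cp2ZrCl2 (20 mol%), CH2Cl2, 0 °C → rt; evaporate excess Me3Al; hexane, n-BuLi, 0 °C; (CH2O)n, THF, rt; aq. HCl
Reagents that add atoms: trimethylaluminium, C[Al](C)C; paraformaldehyde (as formaldehyde), C=O
Why: Negishi zirconium-catalysed carboalumination adds Me–Al syn across the terminal alkyne (Al on the terminal carbon, alkene untouched) and the derived aluminate is hydroxymethylated with retention, which fixes the E geometry of the future C4=C5 bond.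

Step 2
Reactants: 4 (2E)-3-methylhepta-2,6-dien-1-ol
Product: 5 (2E)-3-methylhepta-2,6-dienal
Conditions: (diacetoxyiodo)benzene (1.1 equiv), TEMPO (10 mol%), CH2Cl2, rt
Reagents that add atoms: none
Why: TEMPO-catalysed (oxoammonium) oxidation takes the allylic alcohol to the enal under neutral conditions without E/Z isomerisation or over-oxidation.

Step 3
Reactants: 6 3-methylbutanal
Product: 7 triethyl{[(1Z)-3-methylbut-1-en-1-yl]oxy}silane
Conditions: Et3SiCl, NaI, Et3N, MeCN, rt; pentane extraction, distillation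
Reagents that add atoms: chlorotriethylsilane, CC[Si](Cl)(CC)CC
Why: Soft enolisation with O-silylation by iodotriethylsilane formed in the flask gives the thermodynamically preferred Z silyl enol ether of the aldehyde.

Step 4
Reactants: 5 (2E)-3-methylhepta-2,6-dienal; 7 triethyl{[(1Z)-3-methylbut-1-en-1-yl]oxy}silane
Product: 8 (2S,3S,4E)-5-methyl-2-(propan-2-yl)-3-[(triethylsilyl)oxy]nona-4,8-dienal
Conditions: IDPi Brønsted acid (2 mol%; imidodiphosphorimidate from two 3,3'-bis[3,5-bis(trifluoromethyl)phenyl]-BINOL units with N-triflyl groups, antipode giving Re-face attack on 5), 7 (1.3 equiv), toluene, −60 °C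
Reagents that add atoms: none
Why: Proposed new method: the confined IDPi acid is silylated by 7 to a silylium–imidodiphosphorimidate ion pair that activates enal 5 as its O-silyl oxocarbenium inside the chiral pocket, the Z-enolsilane then adds to the Re face of the carbonyl through a compact synclinal open transition state that the pocket enforces over the extended one (anti relationship, C6 and C7 set together as 3S and 2S), and the silyl group ends on the aldolate oxygen so that the product leaves as its triethylsilyl ether while the bulkier product aldehyde is excluded from a second aldolisation; the closest known reaction type is the IDPi-catalysed single Mukaiyama aldolisation of acetaldehyde- and propanal-derived enolsilanes, extended here to a β-branched enolsilane and an aliphatic β,β-disubstituted enal.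

Step 5
Reactants: 8 (2S,3S,4E)-5-methyl-2-(propan-2-yl)-3-[(triethylsilyl)oxy]nona-4,8-dienal; 9 4,4,5,5-tetramethyl-2-(2-methylprop-2-en-1-yl)-1,3,2-dioxaborolane
Product: 11 (4R,5R,6S,7E)-2,8-dimethyl-5-(propan-2-yl)-6-[(triethylsilyl)oxy]dodeca-1,7,11-trien-4-ol, via pinacol borate ester 10 (not isolated)
Conditions: (R)-TRIP [(R)-3,3'-bis(2,4,6-triisopropylphenyl)-1,1'-binaphthyl-2,2'-diyl hydrogen phosphate] (5 mol%), 4 Å MS, toluene, −30 → 0 °C; aq. NaHCO3
Reagents that add atoms: none
Why: In this chiral phosphoric acid-catalysed allylboration the acid hydrogen-bonds to a boronate oxygen and the methallyl group is delivered through a closed chair transition state to the Re face of the aldehyde, so C8 (4R) is set by the catalyst against the modest Felkin preference of the α-stereocentre.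

Step 6
Reactants: 11 (4R,5R,6S,7E)-2,8-dimethyl-5-(propan-2-yl)-6-[(triethylsilyl)oxy]dodeca-1,7,11-trien-4-ol; 12 3,4,5-trimethoxybenzoyl chloride
Product: 14 (4R,5S,6S,7E)-6-hydroxy-2,8-dimethyl-5-(propan-2-yl)dodeca-1,7,11-trien-4-yl 3,4,5-trimethoxybenzoate, via silyl ether ester 13 (not isolated)
Conditions: Et3N, DMAP, CH2Cl2, 0 °C → rt; then HF·pyridine, THF, 0 °C
Reagents that add atoms: none
Why: DMAP-catalysed acyl transfer esterifies the only free hydroxyl (C8) and fluoride then cleaves the triethylsilyl ether at C6 without touching the ester, the alkenes or any stereocentre.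

Step 7
Reactants: 14 (4R,5S,6S,7E)-6-hydroxy-2,8-dimethyl-5-(propan-2-yl)dodeca-1,7,11-trien-4-yl 3,4,5-trimethoxybenzoate
Product: 15 (4R,5S,6R)-6-[(2S,3S)-3-(but-3-en-1-yl)-3-methyloxiran-2-yl]-6-hydroxy-2-methyl-5-(propan-2-yl)hex-1-en-4-yl 3,4,5-trimethoxybenzoate
Conditions: Ti(OiPr)4 (20 mol%), t-BuOOH (1.5 equiv, decane), 4 Å MS, CH2Cl2, −20 °C
Reagents that add atoms: tert-butyl hydroperoxide, CC(C)(C)OO
Why: In this hydroxyl-directed titanium-catalysed epoxidation (Sharpless type without chiral ligand) the C6 alkoxide binds titanium, the cis C4 methyl forces C6–H to eclipse the alkene (A1,3 strain), and the peroxide oxygen is delivered to the face syn to the C6 oxygen, giving the threo epoxy alcohol (C4 S, C5 S) while the two non-allylic alkenes stay untouched.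

Step 8
Reactants: 15 (4R,5S,6R)-6-[(2S,3S)-3-(but-3-en-1-yl)-3-methyloxiran-2-yl]-6-hydroxy-2-methyl-5-(propan-2-yl)hex-1-en-4-yl 3,4,5-trimethoxybenzoate
Product: 16 (1(10)Z,4S,5S,6R,7S,8R)-4,5-epoxy-6-hydroxygermacr-1(10)-en-8-yl 3,4,5-trimethoxybenzoate
Conditions: second-generation Grubbs catalyst RuCl2(H2IMes)(PCy3)(=CHPh) (10 mol%), toluene (1 mM), 80 °C, argon sparge
Reagents that add atoms: none
Why: In this ring-closing metathesis the ruthenium carbene loads on the monosubstituted alkene and closes onto the 1,1-disubstituted alkene with loss of ethene, and the trisubstituted C1=C10 alkene of the ten-membered ring is expected as the less strained Z isomer next to the trans-oxirane.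

## Compound list

1 | hex-1-en-5-yne | C=CCCC#C | starting material
2 | dimethyl[(1E)-2-methylhexa-1,5-dien-1-yl]alumane | C=CCC/C(C)=C/[Al](C)C | intermediate
3 | lithium butyldimethyl[(1E)-2-methylhexa-1,5-dien-1-yl]aluminate | [Li+].C=CCC/C(C)=C/[Al-](C)(C)CCCC | intermediate
4 | (2E)-3-methylhepta-2,6-dien-1-ol | C=CCC/C(C)=C/CO | intermediate
5 | (2E)-3-methylhepta-2,6-dienal | C=CCC/C(C)=C/C=O | intermediate
6 | 3-methylbutanal (isovaleraldehyde) | CC(C)CC=O | starting material
7 | triethyl{[(1Z)-3-methylbut-1-en-1-yl]oxy}silane | CC(C)/C=C\O[Si](CC)(CC)CC | intermediate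
8 | (2S,3S,4E)-5-methyl-2-(propan-2-yl)-3-[(triethylsilyl)oxy]nona-4,8-dienal | O=C[C@@H](C(C)C)[C@@H](O[Si](CC)(CC)CC)/C=C(\C)CCC=C | intermediate
9 | 4,4,5,5-tetramethyl-2-(2-methylprop-2-en-1-yl)-1,3,2-dioxaborolane (methallylboronic acid pinacol ester) | CC(=C)CB1OC(C)(C)C(C)(C)O1 | starting material
10 | 2-{[(4R,5R,6S,7E)-2,8-dimethyl-5-(propan-2-yl)-6-[(triethylsilyl)oxy]dodeca-1,7,11-trien-4-yl]oxy}-4,4,5,5-tetramethyl-1,3,2-dioxaborolane | CC1(C)OB(O[C@@H]([C@@H](C(C)C)[C@@H](O[Si](CC)(CC)CC)/C=C(\C)CCC=C)CC(C)=C)OC1(C)C | intermediate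
11 | (4R,5R,6S,7E)-2,8-dimethyl-5-(propan-2-yl)-6-[(triethylsilyl)oxy]dodeca-1,7,11-trien-4-ol | O[C@@H]([C@@H](C(C)C)[C@@H](O[Si](CC)(CC)CC)/C=C(\C)CCC=C)CC(C)=C | intermediate
12 | 3,4,5-trimethoxybenzoyl chloride | COc1cc(C(Cl)=O)cc(OC)c1OC | starting material
13 | (4R,5R,6S,7E)-2,8-dimethyl-5-(propan-2-yl)-6-[(triethylsilyl)oxy]dodeca-1,7,11-trien-4-yl 3,4,5-trimethoxybenzoate | COc1cc(C(=O)O[C@@H]([C@@H](C(C)C)[C@@H](O[Si](CC)(CC)CC)/C=C(\C)CCC=C)CC(C)=C)cc(OC)c1OC | intermediate
14 | (4R,5S,6S,7E)-6-hydroxy-2,8-dimethyl-5-(propan-2-yl)dodeca-1,7,11-trien-4-yl 3,4,5-trimethoxybenzoate | COc1cc(C(=O)O[C@@H]([C@@H](C(C)C)[C@@H](O)/C=C(\C)CCC=C)CC(C)=C)cc(OC)c1OC | intermediate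
15 | (4R,5S,6R)-6-[(2S,3S)-3-(but-3-en-1-yl)-3-methyloxiran-2-yl]-6-hydroxy-2-methyl-5-(propan-2-yl)hex-1-en-4-yl 3,4,5-trimethoxybenzoate | COc1cc(C(=O)O[C@@H]([C@@H](C(C)C)[C@@H](O)[C@@H]2O[C@@]2(C)CCC=C)CC(C)=C)cc(OC)c1OC | intermediate
16 | (1(10)Z,4S,5S,6R,7S,8R)-4,5-epoxy-6-hydroxygermacr-1(10)-en-8-yl 3,4,5-trimethoxybenzoate (CNP0260213.11) | COc1cc(C(=O)O[C@@H]2C/C(C)=C\CC[C@]3(C)O[C@H]3[C@H](O)[C@@H]2C(C)C)cc(OC)c1OC | target

## Step count and risk

Total step count: 8. Longest linear sequence: 7 (steps 1, 2, 4, 5, 6, 7, 8 from hex-1-en-5-yne); step 3 is a one-step side branch.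

The three steps most likely to fail:

**Step 4 (the new aldol).** The anti/syn sense with a β-branched enolsilane, the reactivity of a conjugated β,β-disubstituted enal, and the survival of the acid-labile allylic silyl ether under silylium catalysis are all unproven. The fallback sets out from 5 and comes back at 8, using known chemistry. Methyl 3-methylbutanoate is converted with LiN(i-Pr)2 and Me3SiCl (THF, −78 °C) into its silyl ketene acetal [(1-methoxy-3-methylbut-1-en-1-yl)oxy]trimethylsilane F1. The known Lewis-base-catalysed, SiCl4-mediated aldol (chiral binaphthyldiamine-derived bisphosphoramide, 5 mol%, CH2Cl2, −78 °C) is anti-selective with conjugated aldehydes whatever the ketene acetal geometry. It adds F1 to 5 and gives methyl (2S,3S,4E)-3-hydroxy-5-methyl-2-(propan-2-yl)nona-4,8-dienoate F2. Et3SiCl/imidazole (DMF) gives methyl (2S,3S,4E)-5-methyl-2-(propan-2-yl)-3-[(triethylsilyl)oxy]nona-4,8-dienoate F3, and i-Bu2AlH (CH2Cl2, −78 °C) reduces the ester directly to aldehyde 8.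

**Step 5 (catalyst control at C8).** The Felkin preference of the α-branched aldehyde opposes the required sense, and the hindered aldehyde may react slowly. The fallback sets out from 8 and comes back at 11; it replaces carbon-nucleophile addition by hydride addition, for which Felkin–Anh control is matched. 2-Methylallylmagnesium chloride CH2=C(CH3)CH2MgCl (THF, −78 °C) gives the epimer mixture at C8, (5R,6S,7E)-2,8-dimethyl-5-(propan-2-yl)-6-[(triethylsilyl)oxy]dodeca-1,7,11-trien-4-ol F4. Dess–Martin periodinane (NaHCO3, CH2Cl2, 0 °C) gives (5S,6S,7E)-2,8-dimethyl-5-(propan-2-yl)-6-[(triethylsilyl)oxy]dodeca-1,7,11-trien-4-one F5. LiBH(s-Bu)3 (THF, −78 °C) then attacks anti to the large C6 branch, which places the new hydroxyl anti to the isopropyl group and syn to the C6 oxygen, giving 11.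

**Step 8 (ring-closing metathesis).** Closing a ten-membered carbocycle onto a 1,1-disubstituted alkene is demanding; oligomerisation and E/Z mixtures are the likely failures. The fallback sets out from 14 and comes back at 16; it reverses the order of ring formation. Triene 14, which has no oxirane yet, is cyclised (same ruthenium catalyst, CH2Cl2, 1 mM, 40 °C, kept mild because the cyclodeca-1,5-diene can undergo Cope rearrangement) to (1(10)Z,4E,6S,7S,8R)-6-hydroxygermacra-1(10),4-dien-8-yl 3,4,5-trimethoxybenzoate F6. The C4=C5 alkene of the macrocycle is then epoxidised under hydroxyl direction (VO(acac)2, t-BuOOH, CH2Cl2, 0 °C), syn to C6–OH on the outer face, to give 16.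

## Further compounds

F1 | step 4 | [(1-methoxy-3-methylbut-1-en-1-yl)oxy]trimethylsilane (E/Z mixture) | COC(O[Si](C)(C)C)=CC(C)C
F2 | step 4 | methyl (2S,3S,4E)-3-hydroxy-5-methyl-2-(propan-2-yl)nona-4,8-dienoate | COC(=O)[C@@H](C(C)C)[C@@H](O)/C=C(\C)CCC=C
F3 | step 4 | methyl (2S,3S,4E)-5-methyl-2-(propan-2-yl)-3-[(triethylsilyl)oxy]nona-4,8-dienoate | COC(=O)[C@@H](C(C)C)[C@@H](O[Si](CC)(CC)CC)/C=C(\C)CCC=C
F4 | step 5 | (5R,6S,7E)-2,8-dimethyl-5-(propan-2-yl)-6-[(triethylsilyl)oxy]dodeca-1,7,11-trien-4-ol (mixture of C4 epimers) | OC([C@@H](C(C)C)[C@@H](O[Si](CC)(CC)CC)/C=C(\C)CCC=C)CC(C)=C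
F5 | step 5 | (5S,6S,7E)-2,8-dimethyl-5-(propan-2-yl)-6-[(triethylsilyl)oxy]dodeca-1,7,11-trien-4-one | O=C([C@@H](C(C)C)[C@@H](O[Si](CC)(CC)CC)/C=C(\C)CCC=C)CC(C)=C
F6 | step 8 | (1(10)Z,4E,6S,7S,8R)-6-hydroxygermacra-1(10),4-dien-8-yl 3,4,5-trimethoxybenzoate | COc1cc(C(=O)O[C@@H]2C/C(C)=C\CC/C(C)=C/[C@H](O)[C@@H]2C(C)C)cc(OC)c1OC
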